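Take the flask at its end first, and only then ask how soon it gets there.

starting material 0.40 M (in portions, 4); protic impurity 0.0200 M; time 4.0 min; the portions of starting material follow each other after 1.5 s, the first at the start

    starting material ⇌ dormant form (K1 = 0.52, k1 = 0.53 s⁻¹)
    starting material + protic impurity → quenched substrate (k2 = 1.6 M⁻¹ s⁻¹)
    starting material + starting material ⇌ product (K3 = 4.1 M⁻¹, k3 = 0.27 M⁻¹ s⁻¹)

* which holds at 4.0 min: what has brought the reaction to rest, or that it has not come to rest (it is still moving / forward and back rates have come level / all of the starting material has reacted)
* amount of product at 4.0 min, in percent of the starting material charged
* amount of product if the flask were left three thousand times as long, in percent of the starting material charged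

- a species is counted by the starting material in it: one product counts as two
- two of one species on the left: rate k times its square, two consumed each time
- the reaction counts as stopped when no species that holds the starting material changes by six tenths of a point or more over the second half of the time
- run time (flask): 4.0 min

I built my reckoning as a ladder, fastest rung first. Starting material and dormant form relax towards each other with a half-life of 0.447 s, shorter than the 1.5 s between portions, so I let them move as one. Each protic impurity takes one starting material for good. That defines the pool, the starting material charged less the protic impurity charged: 0.380 M. Call the free starting material at the end a. The pool then balances a, plus 0.52 a in the dormant form, plus two times 4.1 M⁻¹ times a squared in the product. This quadratic gave a = 0.142 M.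

At that level the impurity's half-life is 3.06 s. On the next rung, a small excess of product dies away through the back step and the pull of the forward step, thinned by the dormant form, with a half-life of 4.16 s. Both are far shorter than the 4.0 min of the run, so I expected forward and back rates level, with product at 41.2% of the charge, at the asked time and after the long wait.

The forecast said forward and back rates have come level, with 41.2% at the asked time and 41.2% after the long wait, on the grounds that “Both equilibria relax within seconds to tens of seconds”. Its figure and mine were the same.

The simulation gave forward and back rates have come level, 41.2% and 41.2%, and nearly all of the conversion at the asked time was reached by 0.240 min. In this flask at 4.00 min, starting material, product and dormant form together held 95.0% of the charge, and the pool is 95.0% of it. In the neighbouring flask, charged with 0.16 M of starting material, the pool is 0.140 M. The same balance gives a = 0.0675 M and product at 23.4% of that charge. At 4.00 min the simulated neighbouring flask held 23.4% as product and, as its largest share, 42.2% as starting material.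

(The constants belong to no real substance, and the outcome is calculated.)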